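**Retrosynthetic overview**

1. Target 22 ⇒ octa-O-benzyl flavan 21 (global hydrogenolysis) ⇒ phenol–carbinol 20 (upper pyran opened at O1–C2) ⇒ lactol 16 + aryl Grignard 19 (C2–aryl bond).
2. Lactol 16 ⇒ 4-aryl-dihydrocoumarin 15 ⇒ 3-arylindan-1-one 13 by Baeyer–Villiger oxidation, which places O1 between C8a and C2.
3. Feature used: in the upper ring (O1, C2, C3, C4, C4a, C8a) the diaryl-methine C4 is bonded only to carbon (C3, C4a, catechin C8) and H. Without O1 this ring is the cyclopentanone of a 3-arylindan-1-one, with C8a bonded directly to the C2 carbonyl.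
4. Indanone 13 ⇒ chalcone triflate 12 (asymmetric reductive Heck, C4–C4a bond) ⇒ aldehyde 7 (from (+)-catechin 1 by benzylation, C8 bromination, formylation) + acetophenone 9.
5. Ring order: lower chroman (from catechin, untouched) → cyclopentanone (step 8) → lactone by ring expansion (step 9) → opened (step 12) and reclosed as the upper pyran (step 13).

Key step: step 9

**Remarks on the chemistry**

- The target is read as upper unit (2S,4S) with the 2-aryl and 4-aryl groups cis, lower unit (+)-catechin (2R,3S), joined C4 → catechin C8.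
- "Penta-O-benzylcatechin-8-yl" means (2R,3S)-3,5,7-tris(benzyloxy)-2-[3,4-bis(benzyloxy)phenyl]chroman-8-yl.
- Assumption: the sense of induction of the diphosphine in step 8 on this hindered enone is fixed in a pilot run with both ligand antipodes. The two C3 epimers are diastereomers, because the catechin unit is enantiopure, so they can be told apart and the minor one removed.

**Route**

Step 1
Reactants: 1 (+)-catechin
Product: 2 5,7,3',4'-tetra-O-benzyl-(+)-catechin (3-OH free)
Conditions: BnBr (4.2 equiv), K2CO3, DMF, 0 °C → rt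
Reagents that add atoms: benzyl bromide, BrCc1ccccc1
Why: Williamson etherification in which carbonate deprotonates only the four phenols, so the secondary 3-OH stays free and the mild base leaves catechin C2 and C3 untouched.

Step 2
Reactants: 2 5,7,3',4'-tetra-O-benzyl-(+)-catechin
Product: 3 3,5,7,3',4'-penta-O-benzyl-(+)-catechin
Conditions: NaH, BnBr, n-Bu4NI (cat.), DMF, 0 °C → rt
Reagents that add atoms: benzyl bromide, BrCc1ccccc1
Why: Williamson etherification of the secondary alkoxide; with no free phenol left there is no base-induced opening of the pyran ring, so C2 keeps its configuration.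

Step 3
Reactants: 3 3,5,7,3',4'-penta-O-benzyl-(+)-catechin
Product: 4 8-bromo-penta-O-benzylcatechin
Conditions: NBS (1.0 equiv), CH2Cl2, −78 °C → rt
Reagents that add atoms: N-bromosuccinimide, O=C1CCC(=O)N1Br
Why: Electrophilic aromatic bromination, which in 5,7-di-O-benzyl flavan-3-ols goes to C8 in preference to C6 at low temperature; one equivalent of NBS avoids the 6,8-dibromide.

Step 4
Reactants: 4 8-bromo-penta-O-benzylcatechin
Product: 7 penta-O-benzylcatechin-8-carbaldehyde, via aryllithium 5 (not isolated), via lithium hemiaminolate 6 (not isolated)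
Conditions: n-BuLi (1.1 equiv), THF, −78 °C; DMF, −78 → 0 °C; aq. NH4Cl
Reagents that add atoms: N,N-dimethylformamide, CN(C)C=O
Why: Bromine–lithium exchange at −78 °C outruns deprotonation of the benzyl ethers, and the aryllithium is formylated by DMF through the hemiaminolate, which collapses to the aldehyde on work-up.

Step 5
Reactants: 8 1-(2,5-dihydroxyphenyl)ethanone
Product: 9 1-[5-(benzyloxy)-2-hydroxyphenyl]ethanone
Conditions: BnBr (1.0 equiv), K2CO3 (1.1 equiv), acetone, reflux
Reagents that add atoms: benzyl bromide, BrCc1ccccc1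
Why: Chemoselective Williamson etherification, since the 2-OH is held in a hydrogen bond to the acetyl carbonyl and is the poorer nucleophile, so one equivalent of BnBr alkylates the 5-OH.

Step 6
Reactants: 7 penta-O-benzylcatechin-8-carbaldehyde, 9 1-[5-(benzyloxy)-2-hydroxyphenyl]ethanone
Product: 11 (E)-1-[5-(benzyloxy)-2-hydroxyphenyl]-3-(penta-O-benzylcatechin-8-yl)prop-2-en-1-one, via aldol adduct 10 (not isolated)
Conditions: KOH (50% aq.), EtOH/THF, rt → 40 °C; dilute HCl to pH 5 at 0 °C
Reagents that add atoms: none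
Why: Claisen–Schmidt condensation of a non-enolisable aldehyde with the methyl ketone, in which E1cB dehydration of the aldol gives the conjugated E-enone and the benzyl ethers are inert to hydroxide.

Step 7
Reactants: 11 (E)-2'-hydroxychalcone
Product: 12 4-(benzyloxy)-2-[(2E)-3-(penta-O-benzylcatechin-8-yl)prop-2-enoyl]phenyl trifluoromethanesulfonate
Conditions: PhNTf2, Et3N, DMAP (cat.), CH2Cl2, rt
Reagents that add atoms: N-phenylbis(trifluoromethanesulfonimide), O=S(=O)(N(c1ccccc1)S(=O)(=O)C(F)(F)F)C(F)(F)F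
Why: O-Sulfonylation of the phenol with a mild triflyl donor that does not attack the electron-rich arenes, giving the aryl triflate needed for a cationic palladium pathway.

Step 8
Reactants: 12 chalcone triflate
Product: 13 (3S)-6-(benzyloxy)-3-(penta-O-benzylcatechin-8-yl)indan-1-one
Conditions: Pd(OAc)2 (10 mol %), 3,5-Xyl-MeO-BIPHEP (12 mol %, antipode per the remark), HCO2Na (1.5 equiv, in portions), DMF, 80 °C
Reagents that add atoms: none
Why: Asymmetric intramolecular reductive Heck reaction (hydroarylation of the enone) in which the cationic aryl–Pd(diphosphine) from the triflate adds its aryl carbon to the enone β-carbon, the Pd enolate is protonated and formate returns Pd(II) to Pd(0); the new centre C3 (future C4) is set in the insertion step by the chiral diphosphine, the catechin centres being too remote to interfere, and any minor C3 epimer is a diastereomer removable by chromatography.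

Step 9
Reactants: 13 (3S)-6-(benzyloxy)-3-(penta-O-benzylcatechin-8-yl)indan-1-one
Product: 15 (4S)-7-(benzyloxy)-4-(penta-O-benzylcatechin-8-yl)chroman-2-one, via Criegee adduct 14 (not isolated)
Conditions: mCPBA (2.5 equiv), TsOH·H2O (10 mol %), CH2Cl2, 0–4 °C, dark; aq. Na2S2O3/NaHCO3
Reagents that add atoms: 3-chloroperoxybenzoic acid, OOC(=O)c1cccc(Cl)c1
Why: Baeyer–Villiger oxidation in which the acid-activated C1 carbonyl of 13 adds the peracid to give adduct 14 and the aryl carbon C7a then shifts from C1 to the proximal peroxide oxygen as 3-chlorobenzoate leaves, so that one oxygen (future O1) comes to lie between the arene carbon (future C8a) and the carbonyl carbon (future C2). The closest known reaction type is the peracid oxidation of 1-indanones, 3-aryl-1-indanones included, to 3,4-dihydrocoumarins. The six-membered lactone is not closed by a cyclisation but arises by ring expansion of the cyclopentanone through the 1,2-aryl shift, both new bonds (C8a–O1 and O1–C2) lying in the ring. No stereocentre is created, and the diaryl-methine centre (indanone C3, future C4) lies away from the migrating bond and keeps its configuration. Two selectivities are needed: aryl rather than CH2 migration, secured by the better ability of the sp2 aryl carbon to carry positive charge in the migration transition state, and attack on the ketone rather than on the alkoxyarenes, for which the acid catalyst speeds the carbonyl addition while low temperature and a small excess of peracid hold back electrophilic hydroxylation of the catechin A ring.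

Step 10
Reactants: 15 (4S)-7-(benzyloxy)-4-(penta-O-benzylcatechin-8-yl)chroman-2-one
Product: 16 (4S)-7-(benzyloxy)-4-(penta-O-benzylcatechin-8-yl)chroman-2-ol (anomer mixture)
Conditions: DIBAL-H (1.2 equiv), CH2Cl2, −78 °C; Rochelle salt
Reagents that add atoms: none
Why: Partial reduction of a lactone to the lactol, the tetrahedral aluminium acetal being stable at −78 °C until work-up so that over-reduction to the diol is avoided.

Step 11
Reactants: 17 4-bromocatechol
Product: 18 4-bromo-1,2-bis(benzyloxy)benzene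
Conditions: BnBr (2.2 equiv), K2CO3, DMF, rt
Reagents that add atoms: benzyl bromide, BrCc1ccccc1
Why: Williamson etherification of both phenols under carbonate conditions that leave the aryl bromide untouched.

Step 12
Reactants: 16 lactol, 18 4-bromo-1,2-bis(benzyloxy)benzene
Product: 20 5-(benzyloxy)-2-[(1S)-3-[3,4-bis(benzyloxy)phenyl]-3-hydroxy-1-(penta-O-benzylcatechin-8-yl)propyl]phenol (carbinol epimers), via arylmagnesium bromide 19 (not isolated)
Conditions: Mg, THF, reflux (18 → 19, 3 equiv); then 16, THF, 0 °C → rt; sat. aq. NH4Cl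
Reagents that add atoms: none
Why: Grignard addition to a lactol, in which the first equivalent deprotonates 16 and opens it to the magnesium phenoxide–aldehyde and the second adds to the aldehyde; the new carbinol centre forms without control and is left as an epimer mixture because step 13 ionises it.

Step 13
Reactants: 20 phenol–carbinol
Product: 21 (2S,4S)-7-(benzyloxy)-2-[3,4-bis(benzyloxy)phenyl]-4-(penta-O-benzylcatechin-8-yl)chroman (2,4-cis)
Conditions: TsOH·H2O (10 mol %), CH2Cl2, 0 °C → rt
Reagents that add atoms: none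
Why: Acid-catalysed SN1 cycloetherification in which the p-alkoxybenzylic cation at C2 is captured by the phenol oxygen in a six-membered closure (O1–C2); because this bond re-ionises under the same acid, the ring should settle under thermodynamic control into the 2,4-cis half-chair with both aryl groups pseudo-equatorial, so C4 dictates C2 whatever the carbinol configuration.

Step 14
Reactants: 21 octa-O-benzyl flavan
Product: 22 target, (2S,4S)-2-(3,4-dihydroxyphenyl)-7-hydroxychroman-4-yl-(4→8)-(+)-catechin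
Conditions: H2 (1 atm), 20% Pd(OH)2/C, THF/MeOH, rt
Reagents that add atoms: none
Why: Catalytic hydrogenolysis of the eight benzyl ethers under neutral conditions, which normally spare the cyclic benzylic C2–O1 ethers and the C4–C8 bond of benzylated flavan oligomers; no stereocentre is touched.

**Compound list**

1 | (+)-catechin, (2R,3S) | O[C@H]1Cc2c(O)cc(O)cc2O[C@@H]1c1ccc(O)c(O)c1 | starting material
2 | 5,7,3',4'-tetra-O-benzyl-(+)-catechin | c1c(OCc2ccccc2)cc(OCc2ccccc2)c2c1O[C@H](c1ccc(OCc3ccccc3)c(OCc3ccccc3)c1)[C@@H](O)C2 | intermediate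
3 | 3,5,7,3',4'-penta-O-benzyl-(+)-catechin | c1c(OCc2ccccc2)cc(OCc2ccccc2)c2c1O[C@H](c1ccc(OCc3ccccc3)c(OCc3ccccc3)c1)[C@@H](OCc1ccccc1)C2 | intermediate
4 | 8-bromo-penta-O-benzylcatechin | Brc1c(OCc2ccccc2)cc(OCc2ccccc2)c2c1O[C@H](c1ccc(OCc3ccccc3)c(OCc3ccccc3)c1)[C@@H](OCc1ccccc1)C2 | intermediate
5 | 8-lithio-penta-O-benzylcatechin | [Li]c1c(OCc2ccccc2)cc(OCc2ccccc2)c2c1O[C@H](c1ccc(OCc3ccccc3)c(OCc3ccccc3)c1)[C@@H](OCc1ccccc1)C2 | intermediate (not isolated)
6 | lithium (dimethylamino)(penta-O-benzylcatechin-8-yl)methanolate | [Li]OC(N(C)C)c1c(OCc2ccccc2)cc(OCc2ccccc2)c2c1O[C@H](c1ccc(OCc3ccccc3)c(OCc3ccccc3)c1)[C@@H](OCc1ccccc1)C2 | intermediate (not isolated)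
7 | penta-O-benzylcatechin-8-carbaldehyde | O=Cc1c(OCc2ccccc2)cc(OCc2ccccc2)c2c1O[C@H](c1ccc(OCc3ccccc3)c(OCc3ccccc3)c1)[C@@H](OCc1ccccc1)C2 | intermediate
8 | 1-(2,5-dihydroxyphenyl)ethanone | CC(=O)c1cc(O)ccc1O | starting material
9 | 1-[5-(benzyloxy)-2-hydroxyphenyl]ethanone | CC(=O)c1cc(OCc2ccccc2)ccc1O | intermediate
10 | aldol adduct, 1-[5-(benzyloxy)-2-hydroxyphenyl]-3-hydroxy-3-(penta-O-benzylcatechin-8-yl)propan-1-one (carbinol epimers) | O=C(CC(O)c1c(OCc2ccccc2)cc(OCc2ccccc2)c2c1O[C@H](c1ccc(OCc3ccccc3)c(OCc3ccccc3)c1)[C@@H](OCc1ccccc1)C2)c1cc(OCc2ccccc2)ccc1O | intermediate (not isolated)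
11 | (E)-1-[5-(benzyloxy)-2-hydroxyphenyl]-3-(penta-O-benzylcatechin-8-yl)prop-2-en-1-one | O=C(/C=C/c1c(OCc2ccccc2)cc(OCc2ccccc2)c2c1O[C@H](c1ccc(OCc3ccccc3)c(OCc3ccccc3)c1)[C@@H](OCc1ccccc1)C2)c1cc(OCc2ccccc2)ccc1O | intermediate
12 | 4-(benzyloxy)-2-[(2E)-3-(penta-O-benzylcatechin-8-yl)prop-2-enoyl]phenyl trifluoromethanesulfonate | O=C(/C=C/c1c(OCc2ccccc2)cc(OCc2ccccc2)c2c1O[C@H](c1ccc(OCc3ccccc3)c(OCc3ccccc3)c1)[C@@H](OCc1ccccc1)C2)c1cc(OCc2ccccc2)ccc1OS(=O)(=O)C(F)(F)F | intermediate
13 | (3S)-6-(benzyloxy)-3-(penta-O-benzylcatechin-8-yl)indan-1-one (key-step precursor) | O=C4C[C@H](c1c(OCc2ccccc2)cc(OCc2ccccc2)c2c1O[C@H](c1ccc(OCc3ccccc3)c(OCc3ccccc3)c1)[C@@H](OCc1ccccc1)C2)c5ccc(OCc6ccccc6)cc54 | intermediate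
14 | Criegee adduct, 1-hydroxy-1-(3-chlorobenzoylperoxy) derivative of 13 | OC4(OOC(=O)c7cccc(Cl)c7)C[C@H](c1c(OCc2ccccc2)cc(OCc2ccccc2)c2c1O[C@H](c1ccc(OCc3ccccc3)c(OCc3ccccc3)c1)[C@@H](OCc1ccccc1)C2)c5ccc(OCc6ccccc6)cc54 | intermediate (not isolated)
15 | (4S)-7-(benzyloxy)-4-(penta-O-benzylcatechin-8-yl)chroman-2-one (key-step product) | O=C4C[C@H](c1c(OCc2ccccc2)cc(OCc2ccccc2)c2c1O[C@H](c1ccc(OCc3ccccc3)c(OCc3ccccc3)c1)[C@@H](OCc1ccccc1)C2)c5ccc(OCc6ccccc6)cc5O4 | intermediate
16 | (4S)-7-(benzyloxy)-4-(penta-O-benzylcatechin-8-yl)chroman-2-ol (anomers) | OC4C[C@H](c1c(OCc2ccccc2)cc(OCc2ccccc2)c2c1O[C@H](c1ccc(OCc3ccccc3)c(OCc3ccccc3)c1)[C@@H](OCc1ccccc1)C2)c5ccc(OCc6ccccc6)cc5O4 | intermediate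
17 | 4-bromocatechol | Oc1ccc(Br)cc1O | starting material
18 | 4-bromo-1,2-bis(benzyloxy)benzene | Brc1ccc(OCc2ccccc2)c(OCc2ccccc2)c1 | intermediate
19 | [3,4-bis(benzyloxy)phenyl]magnesium bromide | Br[Mg]c1ccc(OCc2ccccc2)c(OCc2ccccc2)c1 | intermediate (not isolated)
20 | 5-(benzyloxy)-2-[(1S)-3-[3,4-bis(benzyloxy)phenyl]-3-hydroxy-1-(penta-O-benzylcatechin-8-yl)propyl]phenol (carbinol epimers) | OC(c1ccc(OCc2ccccc2)c(OCc2ccccc2)c1)C[C@H](c1c(OCc2ccccc2)cc(OCc2ccccc2)c2c1O[C@H](c1ccc(OCc3ccccc3)c(OCc3ccccc3)c1)[C@@H](OCc1ccccc1)C2)c1ccc(OCc2ccccc2)cc1O | intermediate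
21 | (2S,4S)-7-(benzyloxy)-2-[3,4-bis(benzyloxy)phenyl]-4-(penta-O-benzylcatechin-8-yl)chroman (2,4-cis) | c1ccccc1COc1ccc2c(c1)O[C@H](c1ccc(OCc3ccccc3)c(OCc3ccccc3)c1)C[C@@H]2c1c(OCc2ccccc2)cc(OCc2ccccc2)c2c1O[C@H](c1ccc(OCc3ccccc3)c(OCc3ccccc3)c1)[C@@H](OCc1ccccc1)C2 | intermediate
22 | CNP0227165.3, (2S,4S)-2-(3,4-dihydroxyphenyl)-7-hydroxychroman-4-yl-(4→8)-(+)-catechin | Oc1ccc2c(c1)O[C@H](c1ccc(O)c(O)c1)C[C@@H]2c1c(O)cc(O)c2c1O[C@H](c1ccc(O)c(O)c1)[C@@H](O)C2 | target

**Step count**

Total steps: 14. Longest linear sequence: 12 steps (from 1 through steps 1–4, 6–10 and 12–14 to 22).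

**Steps most likely to fail**

Step 9 (Baeyer–Villiger oxidation). The aryl carbon that must migrate carries only a meta-alkoxy group, so the rearrangement of the peracid adduct may be slow. Electrophilic oxygen transfer to the one unsubstituted position (catechin C6) of the trialkoxy A ring, followed by over-oxidation, could then overtake lactone formation. Migration of the CH2 group would give the isomeric isochromanone. The fallback keeps the oxygen insertion but blocks the vulnerable position; it sets out from 13 and comes back to the route at 22. NBS (1 equiv, CH2Cl2, −78 → 0 °C) brominates catechin C6 of 13 to give (3S)-6-(benzyloxy)-3-(6-bromo-penta-O-benzylcatechin-8-yl)indan-1-one F1. The peracid oxidation of step 9, now on a fully substituted and bromine-deactivated A ring, should pass through the bromo Criegee adduct F2 to the bromo lactone F3. Steps 10, 12 and 13 are run unchanged on the bromo series and should give the bromo lactol F4, the bromo phenol–carbinol F5 and the bromo octa-O-benzyl flavan F6. The final hydrogenolysis (H2, Pd(OH)2/C, THF/MeOH, with Et3N to take up HBr) removes the bromine together with the eight benzyl groups and delivers 22.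

Step 8 (asymmetric reductive Heck). The β-carbon carries a 2,6-dioxygenated aryl group, so facial discrimination in the insertion may be poor. Formate may also reduce the aryl–palladium species before it inserts (loss of the triflate without ring closure), and the Pd enolate may lose a β-hydride to give the indenone. The fallback replaces palladium hydroarylation by a rhodium conjugate addition; it sets out from 12 and comes back at 13. Miyaura borylation of 12 (B2pin2, PdCl2(dppf), KOAc, dioxane, 80 °C, conditions under which transmetalation with the diboron should outrun the five-membered insertion) gives the 2'-(pinacolboryl)chalcone F7. Rhodium-catalysed asymmetric intramolecular 1,4-addition ([RhCl(C2H4)2]2, MonoPhos or a chiral diene, antipode chosen as in the remark, aq. K3PO4, toluene, rt → 50 °C) then closes the ring to 13. This path has no hydride source and no β-hydride elimination route, since the rhodium enolate is simply protonated by water.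

Step 13 (acid-mediated ring closure). Equilibration to the 2,4-cis isomer may be incomplete, and the acid may ionise the wrong bond, either cleaving C4–catechin C8 by protonation of the trialkoxyarene or opening the lower pyran ring. The fallback makes the closure stereospecific under neutral conditions; it sets out from 20 and comes back at 21. MnO2 (CH2Cl2, rt) oxidises the electron-rich benzylic carbinol of 20 to the ketone 1-[3,4-bis(benzyloxy)phenyl]-3-[4-(benzyloxy)-2-hydroxyphenyl]-3-(penta-O-benzylcatechin-8-yl)propan-1-one F8. CBS reduction ((S)-Me-CBS, BH3·SMe2 in excess for the free phenol, THF, −20 °C), by the usual model for aryl alkyl ketones, should give the single (R)-carbinol F9. Mitsunobu cyclisation (PPh3, DIAD, THF, 0 °C) then forms O1–C2 with inversion to the (2S) centre of 21.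

**Further compounds**

F1 | step 9 | (3S)-6-(benzyloxy)-3-(6-bromo-penta-O-benzylcatechin-8-yl)indan-1-one | O=C4C[C@H](c1c(OCc2ccccc2)c(Br)c(OCc2ccccc2)c2c1O[C@H](c1ccc(OCc3ccccc3)c(OCc3ccccc3)c1)[C@@H](OCc1ccccc1)C2)c5ccc(OCc6ccccc6)cc54
F2 | step 9 | bromo Criegee adduct, 1-hydroxy-1-(3-chlorobenzoylperoxy) derivative of F1 | OC4(OOC(=O)c7cccc(Cl)c7)C[C@H](c1c(OCc2ccccc2)c(Br)c(OCc2ccccc2)c2c1O[C@H](c1ccc(OCc3ccccc3)c(OCc3ccccc3)c1)[C@@H](OCc1ccccc1)C2)c5ccc(OCc6ccccc6)cc54
F3 | step 9 | bromo lactone, (4S)-7-(benzyloxy)-4-(6-bromo-penta-O-benzylcatechin-8-yl)chroman-2-one | O=C4C[C@H](c1c(OCc2ccccc2)c(Br)c(OCc2ccccc2)c2c1O[C@H](c1ccc(OCc3ccccc3)c(OCc3ccccc3)c1)[C@@H](OCc1ccccc1)C2)c5ccc(OCc6ccccc6)cc5O4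
F4 | step 9 | bromo lactol, (4S)-7-(benzyloxy)-4-(6-bromo-penta-O-benzylcatechin-8-yl)chroman-2-ol | OC4C[C@H](c1c(OCc2ccccc2)c(Br)c(OCc2ccccc2)c2c1O[C@H](c1ccc(OCc3ccccc3)c(OCc3ccccc3)c1)[C@@H](OCc1ccccc1)C2)c5ccc(OCc6ccccc6)cc5O4
F5 | step 9 | bromo phenol–carbinol, 6-bromo analogue of 20 | OC(c1ccc(OCc2ccccc2)c(OCc2ccccc2)c1)C[C@H](c1c(OCc2ccccc2)c(Br)c(OCc2ccccc2)c2c1O[C@H](c1ccc(OCc3ccccc3)c(OCc3ccccc3)c1)[C@@H](OCc1ccccc1)C2)c1ccc(OCc2ccccc2)cc1O
F6 | step 9 | bromo octa-O-benzyl flavan, 6-bromo analogue of 21 | c1ccccc1COc1ccc2c(c1)O[C@H](c1ccc(OCc3ccccc3)c(OCc3ccccc3)c1)C[C@@H]2c1c(OCc2ccccc2)c(Br)c(OCc2ccccc2)c2c1O[C@H](c1ccc(OCc3ccccc3)c(OCc3ccccc3)c1)[C@@H](OCc1ccccc1)C2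
F7 | step 8 | (E)-1-[5-(benzyloxy)-2-(4,4,5,5-tetramethyl-1,3,2-dioxaborolan-2-yl)phenyl]-3-(penta-O-benzylcatechin-8-yl)prop-2-en-1-one | O=C(/C=C/c1c(OCc2ccccc2)cc(OCc2ccccc2)c2c1O[C@H](c1ccc(OCc3ccccc3)c(OCc3ccccc3)c1)[C@@H](OCc1ccccc1)C2)c1cc(OCc2ccccc2)ccc1B1OC(C)(C)C(C)(C)O1
F8 | step 13 | 1-[3,4-bis(benzyloxy)phenyl]-3-[4-(benzyloxy)-2-hydroxyphenyl]-3-(penta-O-benzylcatechin-8-yl)propan-1-one, (3S) | O=C(c1ccc(OCc2ccccc2)c(OCc2ccccc2)c1)C[C@H](c1c(OCc2ccccc2)cc(OCc2ccccc2)c2c1O[C@H](c1ccc(OCc3ccccc3)c(OCc3ccccc3)c1)[C@@H](OCc1ccccc1)C2)c1ccc(OCc2ccccc2)cc1O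
F9 | step 13 | (R)-carbinol, single epimer of 20 | O[C@@H](c1ccc(OCc2ccccc2)c(OCc2ccccc2)c1)C[C@H](c1c(OCc2ccccc2)cc(OCc2ccccc2)c2c1O[C@H](c1ccc(OCc3ccccc3)c(OCc3ccccc3)c1)[C@@H](OCc1ccccc1)C2)c1ccc(OCc2ccccc2)cc1O
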